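**Plan**
Ring labels: A = methoxy-bearing 1,2,3-trisubstituted ring, B = meta-phenylene, C = catechol ring (O-3 arylated, O-4 free), D = para-phenylene. The only ring to build is the 18-membered macrocycle.
Enabling feature: the ether-bearing carbon C-4 of ring D lies para to C-1, which holds the benzylic carbon of the D–CH2–CH2–A bridge. With that bridge carbon as a ketone, a fluoride at C-4 is a vinylogous acyl fluoride, so O-3 of ring C can close the macrocycle by SNAr with no foreign activating group.
Cuts (retrosynthetic order): bridge C=O and O-4 benzyl (one hydrogenation); O-3(C)–C-4(D); the bond between the two A–D bridge carbons (HWE of the ring-A aldehyde with a 4-fluorobenzoyl anion equivalent); C-3(B)–CH2 (B-alkyl Suzuki); C-2(A)–O(B) (SNAr ortho to the same aldehyde).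
Forward: A–O–B is joined, ring C is attached through an already saturated bridge, ring D is added, then come the single ring closure and a global reduction. The carbonyl moves from the A-side to the D-side bridge carbon and activates each aryl fluoride in turn.
Stereochemistry: the target has no stereocentre; the enamine geometry and the racemic phosphonate carbon are erased on the way.

Key step: step 7

Assumption: the 18-membered ring is taken as conformationally mobile at room temperature, so no planar or axial chirality has to be controlled, and all starting materials are taken as catalogue compounds.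

Step 1
Reactants: 1 4-(benzyloxy)-3-hydroxybenzaldehyde
Product: 2 4-(benzyloxy)-3-(methoxymethoxy)benzaldehyde
Conditions: MOMCl, K2CO3, acetone, 0 °C to rt
Reagents that add atoms: chloromethyl methyl ether (MOMCl), COCCl
Why: Williamson-type O-alkylation (MOM protection) of the only free phenol masks O-3 of ring C with an acetal that survives base, borane and palladium and falls in the acid hydrolysis of step 6, while the O-4 benzyl ether stays to the end.

Step 2
Reactants: 2 4-(benzyloxy)-3-(methoxymethoxy)benzaldehyde
Product: 3 1-(benzyloxy)-4-ethenyl-2-(methoxymethoxy)benzene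
Conditions: MePPh3Br, KOtBu, THF, 0 °C to rt
Reagents that add atoms: methyltriphenylphosphonium bromide, C[P+](c1ccccc1)(c1ccccc1)c1ccccc1.[Br-]
Why: Wittig methylenation of a non-enolisable aromatic aldehyde with the unstabilised ylide should give the styrene needed for hydroboration, and the acetal and the benzyl ether are inert to the base.

Step 3
Reactants: 4 2-fluoro-3-methoxybenzaldehyde; 5 3-bromophenol
Product: 6 2-(3-bromophenoxy)-3-methoxybenzaldehyde
Conditions: K2CO3, DMAc, 130 °C, N2
Reagents that add atoms: none
Why: Nucleophilic aromatic substitution by addition–elimination, in which the formyl group ortho to the fluoride takes up the charge of the Meisenheimer adduct so that the phenoxide of 5 displaces fluoride despite the flanking methoxy group, while the unactivated C–Br bond is kept for step 4.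

Step 4
Reactants: 3 1-(benzyloxy)-4-ethenyl-2-(methoxymethoxy)benzene; 7 9-borabicyclo[3.3.1]nonane (9-BBN-H); 6 2-(3-bromophenoxy)-3-methoxybenzaldehyde
Product: 9 2-(3-{2-[4-(benzyloxy)-3-(methoxymethoxy)phenyl]ethyl}phenoxy)-3-methoxybenzaldehyde, via B-alkyl-9-BBN 8 (not isolated)
Conditions: 7 (1.0 equiv), THF, 0 °C to rt; then 6, PdCl2(dppf) (3 mol %), K2CO3, DMF–THF–H2O, 50 °C
Reagents that add atoms: none
Why: Anti-Markovnikov hydroboration of the styrene followed by B-alkyl Suzuki–Miyaura coupling joins the sp3 carbon to ring B and gives the saturated B–C bridge directly, so no alkene hydrogenation endangers the benzyl ether, and with no excess B–H and the borane held as its hydroxy-ate complex the aryl aldehyde should survive.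

Step 5
Reactants: 10 4-fluorobenzaldehyde
Product: 11 diphenyl [(4-fluorophenyl)(phenylamino)methyl]phosphonate (racemic)
Conditions: PhNH2, (PhO)2P(O)H, iPrOH, rt
Reagents that add atoms: aniline, Nc1ccccc1; diphenyl phosphite, O=[PH](Oc1ccccc1)Oc1ccccc1
Why: Kabachnik–Fields three-component condensation, in which the imine of 10 and aniline adds the P–H bond of diphenyl phosphite to give the racemic N,P-acetal, an acyl-anion equivalent of the 4-fluorobenzoyl group whose stereocentre is erased in step 6.

Step 6
Reactants: 9 2-(3-{2-[4-(benzyloxy)-3-(methoxymethoxy)phenyl]ethyl}phenoxy)-3-methoxybenzaldehyde; 11 diphenyl [(4-fluorophenyl)(phenylamino)methyl]phosphonate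
Product: 14 2-[2-(3-{2-[4-(benzyloxy)-3-hydroxyphenyl]ethyl}phenoxy)-3-methoxyphenyl]-1-(4-fluorophenyl)ethan-1-one, via N-phenyl enamine 12 (not isolated), via MOM-protected ketone 13 (not isolated)
Conditions: Cs2CO3, THF–iPrOH, rt; then 3 M aq HCl, 50 °C
Reagents that add atoms: water, O
Why: Horner–Wadsworth–Emmons olefination of the α-anilinophosphonate with the aldehyde gives the enamine, whose acid hydrolysis places the carbonyl on the bridge carbon next to ring D, and the same acid cleaves the MOM acetal, so the 4-fluorophenyl benzyl ketone and the free O-3 phenol are unveiled in one operation.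

Step 7
Reactants: 14 2-[2-(3-{2-[4-(benzyloxy)-3-hydroxyphenyl]ethyl}phenoxy)-3-methoxyphenyl]-1-(4-fluorophenyl)ethan-1-one
Product: 15 macrocyclic ketone (the O-4 benzyl ether of the target with C=O at the bridge carbon attached to ring D)
Conditions: K2CO3 (3 equiv, ground), degassed DMSO, Ar, 120 °C, 14 added by syringe pump, final 2 mM
Reagents that add atoms: none
Why: Carbonate reversibly deprotonates the only free hydroxyl (O-3 of ring C), the phenoxide adds to C-4 of ring D to give a Meisenheimer anion whose charge runs through the ring into the para ketone oxygen, and loss of fluoride restores aromaticity (addition–elimination SNAr). The closest known reaction type is the ketone-activated fluoride displacement that builds aryl ether ketones, including macrocyclic aryl ether ketones made under pseudo-high dilution, together with the SNAr cycloetherification of macrocyclic diaryl ethers that uses nitro or sulfonyl activators. The one ring closed is the 18-membered macrocycle, formed by attack of the tethered oxygen on an sp2 ring carbon from above the face of ring D; the 14-atom tether spans the para positions without undue strain and its ortho (ring A) and two meta (rings B and C) junctions act as turns, so mainly entropy has to be paid, which slow addition handles. No stereocentre is formed. Site selectivity is secured by the substrate, since O-4 is benzylated, rings A to C are electron-rich and carry no leaving group, and only the fluoride para to the ketone is activated. The acidic bridge CH2 competes for base, but its enolate cannot reach ring D within the molecule and exchanges protons rapidly with the phenol in the carbonate/hydrogencarbonate buffer, so the phenoxide–ketone form drains the equilibrium; argon excludes α-oxidation and DMSO avoids the amine that DMF releases on heating.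

Step 8
Reactants: 15 macrocyclic ketone
Product: 16 target macrocycle CNP0309263.0
Conditions: H2 (3 bar), 10% Pd/C, AcOH–EtOAc, cat. HClO4, 40 °C
Reagents that add atoms: none
Why: Catalytic hydrogenation and hydrogenolysis, in which under acid the aryl ketone on the aryloxy-donor ring D is reduced through the benzylic alcohol to CH2 while the O-benzyl group leaves as toluene, and the methyl ether, the diaryl ethers and the arene rings are inert under these conditions.

**Compound list**
1 | 4-(benzyloxy)-3-hydroxybenzaldehyde | O=Cc1ccc(OCc2ccccc2)c(O)c1 | starting material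
2 | 4-(benzyloxy)-3-(methoxymethoxy)benzaldehyde | O=Cc1ccc(OCc2ccccc2)c(OCOC)c1 | intermediate
3 | 1-(benzyloxy)-4-ethenyl-2-(methoxymethoxy)benzene | C=Cc1ccc(OCc2ccccc2)c(OCOC)c1 | intermediate
4 | 2-fluoro-3-methoxybenzaldehyde | COc1cccc(C=O)c1F | starting material
5 | 3-bromophenol | Oc1cccc(Br)c1 | starting material
6 | 2-(3-bromophenoxy)-3-methoxybenzaldehyde | COc1cccc(C=O)c1Oc1cccc(Br)c1 | intermediate
7 | 9-borabicyclo[3.3.1]nonane (9-BBN-H, sold as dimer or THF solution) | B1C2CCCC1CCC2 | starting material
8 | 9-{2-[4-(benzyloxy)-3-(methoxymethoxy)phenyl]ethyl}-9-borabicyclo[3.3.1]nonane (not isolated) | COCOc1cc(CCB2C3CCCC2CCC3)ccc1OCc1ccccc1 | intermediate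
9 | 2-(3-{2-[4-(benzyloxy)-3-(methoxymethoxy)phenyl]ethyl}phenoxy)-3-methoxybenzaldehyde | COc1cccc(C=O)c1Oc1cccc(CCc2ccc(OCc3ccccc3)c(OCOC)c2)c1 | intermediate
10 | 4-fluorobenzaldehyde | O=Cc1ccc(F)cc1 | starting material
11 | diphenyl [(4-fluorophenyl)(phenylamino)methyl]phosphonate (racemic) | O=P(Oc1ccccc1)(Oc1ccccc1)C(Nc1ccccc1)c1ccc(F)cc1 | intermediate
12 | N-phenyl enamine of ketone 13, alkene geometry not defined (not isolated) | COc1cccc(C=C(Nc2ccccc2)c2ccc(F)cc2)c1Oc1cccc(CCc2ccc(OCc3ccccc3)c(OCOC)c2)c1 | intermediate
13 | 2-[2-(3-{2-[4-(benzyloxy)-3-(methoxymethoxy)phenyl]ethyl}phenoxy)-3-methoxyphenyl]-1-(4-fluorophenyl)ethan-1-one (not isolated) | COc1cccc(CC(=O)c2ccc(F)cc2)c1Oc1cccc(CCc2ccc(OCc3ccccc3)c(OCOC)c2)c1 | intermediate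
14 | 2-[2-(3-{2-[4-(benzyloxy)-3-hydroxyphenyl]ethyl}phenoxy)-3-methoxyphenyl]-1-(4-fluorophenyl)ethan-1-one | COc1cccc(CC(=O)c2ccc(F)cc2)c1Oc1cccc(CCc2ccc(OCc3ccccc3)c(O)c2)c1 | intermediate
15 | macrocyclic ketone: O-4 benzyl ether of the target with C=O at the bridge carbon on ring D | COc1cccc2c1Oc1cccc(c1)CCc1ccc(OCc3ccccc3)c(c1)Oc1ccc(cc1)C(=O)C2 | intermediate
16 | CNP0309263.0, 18-membered bis(bibenzyl) macrocycle with OMe on ring A and free OH on ring C (achiral) | COc1cccc2c1Oc1cccc(c1)CCc1ccc(O)c(c1)Oc1ccc(cc1)CC2 | target

Total step count: 8. Longest linear sequence: 6 (steps 1, 2, 4, 6, 7, 8).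

**Steps most likely to fail**

Step 7: intermolecular etherification (oligomerisation) may outrun ring closure, and extensive enolisation of the bridge ketone may switch off the activation of the fluoride. The fallback replaces SNAr by copper-catalysed coupling of an unactivated aryl bromide at the same bond.
- It sets out from 9.
- Wittig olefination with (4-bromobenzyl)triphenylphosphonium bromide (KOtBu, THF) should give the bromostilbene F1.
- Diimide reduction (TsNHNH2, NaOAc, aq DME, reflux) spares C–Br and O-benzyl and should give the MOM-protected bromo-bis(bibenzyl) F2.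
- Acid (HCl, MeOH, 50 °C) should give the bromophenol F3.
- Intramolecular Ullmann ether synthesis (CuI, N,N-dimethylglycine, Cs2CO3, dioxane, 100 °C, high dilution) should give the O-benzyl macrocycle F4.
- Neutral hydrogenolysis (H2, Pd/C, EtOAc) comes back to the route at 16.

Step 4: hydride transfer from boron to the aldehyde of 6, or protodeboronation and β-hydride elimination of the alkyl partner, may erode the coupling. The fallback builds the bridge by olefination and reduction before any aldehyde-bearing ring A is present.
- It sets out from 2.
- Wittig olefination with (3-hydroxybenzyl)triphenylphosphonium bromide (2 equiv KOtBu, THF) should give the hydroxystilbene F5.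
- Diimide reduction (TsNHNH2, NaOAc, aq DME, reflux) should give the bibenzyl phenol F6.
- SNAr of F6 on 4 (K2CO3, DMAc, 130 °C) comes back to the route at 9.

Step 8: the reduction may stall at the benzylic alcohol because hydrogenolysis on the metal surface is slow inside the macrocycle. The fallback uses ionic hydrogenation instead of surface hydrogenolysis.
- It sets out from 15.
- Neutral hydrogenolysis (H2, 1 atm, Pd/C, EtOAc) should remove only the benzyl group and give the hydroxy ketone F7.
- Kursanov–Parnes reduction (Et3SiH, TFA, CH2Cl2, rt) passes through the p-aryloxybenzyl cation and comes back to the route at 16. Any benzylic alcohol formed on the way converges to the same product.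

**Further compounds**
F1 | step 7 | bromostilbene from 9, ring A–CH=CH–C6H4-4-Br (E/Z mixture) | COc1cccc(C=Cc2ccc(Br)cc2)c1Oc1cccc(CCc2ccc(OCc3ccccc3)c(OCOC)c2)c1
F2 | step 7 | MOM-protected bromo-bis(bibenzyl) | COc1cccc(CCc2ccc(Br)cc2)c1Oc1cccc(CCc2ccc(OCc3ccccc3)c(OCOC)c2)c1
F3 | step 7 | bromophenol, seco compound for the Ullmann closure | COc1cccc(CCc2ccc(Br)cc2)c1Oc1cccc(CCc2ccc(OCc3ccccc3)c(O)c2)c1
F4 | step 7 | O-benzyl macrocycle (O-4 benzyl ether of the target) | COc1cccc2c1Oc1cccc(c1)CCc1ccc(OCc3ccccc3)c(c1)Oc1ccc(cc1)CC2
F5 | step 4 | hydroxystilbene, 3-{2-[4-(benzyloxy)-3-(methoxymethoxy)phenyl]ethenyl}phenol (E/Z mixture) | Oc1cccc(C=Cc2ccc(OCc3ccccc3)c(OCOC)c2)c1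
F6 | step 4 | bibenzyl phenol, 3-{2-[4-(benzyloxy)-3-(methoxymethoxy)phenyl]ethyl}phenol | Oc1cccc(CCc2ccc(OCc3ccccc3)c(OCOC)c2)c1
F7 | step 8 | hydroxy ketone, debenzylated macrocyclic ketone | COc1cccc2c1Oc1cccc(c1)CCc1ccc(O)c(c1)Oc1ccc(cc1)C(=O)C2
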